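**Retrosynthetic overview**
- Feature: in the γ-butyrolactone ring (O1, C2=O, C3, C4, C5) the veratryl CH2 sits on C4, β to the carbonyl. The CH2 that leads to C4' of the 2-pyrone ring sits on C3, α to the carbonyl and trans to the first, so C3–C4 is read as the C=C of a butenolide.
- Disconnections: C4–C(benzylic) goes back to the veratraldehyde carbon, made nucleophilic as its lithiated 1,3-dithiane. C3–CH2 goes back to a 4-(bromomethyl)-2-pyrone-6-carboxylate. Both bonds are made in one flask on (5R)-5-(l-menthyloxy)furan-2(5H)-one, whose acetal carbon C5 passes the menthol chirality to C4 and then C3 and ends as the lactone CH2.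
- Ring order: the pyrone ring is closed first, by vinylogous Claisen condensation of ethyl 3-methylbut-2-enoate with diethyl oxalate followed by acid lactonisation. The butenolide ring comes from the furan ring of furfural and the dithiane ring is temporary. The lactone ring is opened at C5 and reclosed after aldehyde reduction.
- Nickel-based desulfurisation and basic borohydride would attack the pyrone, so the end game stays acidic: aqueous TFA, NaBH(OAc)3, PhI(OCOCF3)2 hydrolysis of the dithiane, then Et3SiH/TFA deoxygenation of the aryl ketone.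

Key step: step 7

Remark: lactone atoms are numbered O1, C2 (C=O), C3, C4, C5 and pyrone atoms O1', C2' (C=O), C3' to C6' (C6' bears the carboxyl group); the target SMILES is read as (3R,4R), 3,4-trans; l-menthyl stands for (1R,2S,5R)-5-methyl-2-(propan-2-yl)cyclohexyl.

**Step 1**
Reactants: 1 furfural
Product: 3 5-hydroxyfuran-2(5H)-one (racemic), via furfural endoperoxide 2 (not isolated)
Conditions: O2, methylene blue (cat.), MeOH, visible light, 0 °C to rt
Reagents that add atoms: dioxygen, O=O
Why: Dye-sensitised singlet-oxygen [4+2] cycloaddition to the furan gives endoperoxide 2, whose formyl group is attacked by methanol and expelled as methyl formate in a Grob-type fragmentation that leaves the racemic pseudo-acid 3.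

**Step 2**
Reactants: 3 5-hydroxyfuran-2(5H)-one; 4 (-)-menthol
Product: 5 (5R)-5-(l-menthyloxy)furan-2(5H)-one
Conditions: (+)-camphorsulfonic acid (cat.), toluene, reflux, azeotropic removal of water; crystallisation from petroleum ether, −20 °C; mother liquor re-equilibrated with the acid and crystallised again
Reagents that add atoms: none
Why: Acid-catalysed acetalisation of the pseudo-acid gives both C5 epimers, which interconvert under the acid while only the (5R) epimer crystallises, so C5 is set by a crystallisation-induced asymmetric transformation against the fixed menthol stereocentres.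

**Step 3**
Reactants: 6 veratraldehyde
Product: 7 2-(3,4-dimethoxyphenyl)-1,3-dithiane
Conditions: HS(CH2)3SH, BF3·OEt2 (cat.), CH2Cl2, 0 °C to rt
Reagents that add atoms: propane-1,3-dithiol, SCCCS
Why: Lewis-acid-catalysed thioacetalisation of an aromatic aldehyde is fast and leaves the aryl methyl ethers untouched.

**Step 4**
Reactants: 8 ethyl 3-methylbut-2-enoate; 9 diethyl oxalate
Product: 11 4-methyl-2-oxo-2H-pyran-6-carboxylic acid, via potassium dienolate 10 (not isolated)
Conditions: KOEt, THF, 0 °C to rt; then conc. aq. HCl, reflux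
Reagents that add atoms: water, O
Why: In this vinylogous Claisen condensation the dienolate of 8 is acylated by oxalate at its γ-carbon because only that product is drained off as the stabilised salt 10, and hot HCl then isomerises the diene, closes the enol oxygen onto the butenoate ester (a ring closure that needs ethoxide rather than tert-butoxide as leaving group, hence ethyl esters here) and hydrolyses the remaining ester.

**Step 5**
Reactants: 11 4-methyl-2-oxo-2H-pyran-6-carboxylic acid
Product: 12 tert-butyl 4-methyl-2-oxo-2H-pyran-6-carboxylate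
Conditions: Cl3CC(=NH)Ot-Bu, THF/cyclohexane, rt
Reagents that add atoms: tert-butyl 2,2,2-trichloroacetimidate, CC(C)(C)OC(=N)C(Cl)(Cl)Cl
Why: Trichloroacetimidate esterification of this fairly strong acid runs by proton transfer and capture of the tert-butyl cation, with no base or nucleophile present that could open the pyrone.

**Step 6**
Reactants: 12 tert-butyl 4-methyl-2-oxo-2H-pyran-6-carboxylate
Product: 13 tert-butyl 4-(bromomethyl)-2-oxo-2H-pyran-6-carboxylate
Conditions: NBS (1.0 equiv), AIBN (cat.), PhCF3, 85 °C
Reagents that add atoms: N-bromosuccinimide, O=C1CCC(=O)N1Br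
Why: In this Wohl–Ziegler bromination the C4' methyl group, which corresponds to the β-methyl of a 3-methylbut-2-enoate, holds the only allylic hydrogens, and the two acyl groups leave the ring too electron-poor for ionic bromination at C3' or C5'.

**Step 7**
Reactants: 7 2-(3,4-dimethoxyphenyl)-1,3-dithiane; 5 (5R)-5-(l-menthyloxy)furan-2(5H)-one; 13 tert-butyl 4-(bromomethyl)-2-oxo-2H-pyran-6-carboxylate
Product: 16 tert-butyl 4-{[(3R,4R,5R)-4-[2-(3,4-dimethoxyphenyl)-1,3-dithian-2-yl]-5-(l-menthyloxy)-2-oxotetrahydrofuran-3-yl]methyl}-2-oxo-2H-pyran-6-carboxylate, via 2-lithiodithiane 14 (not isolated), via lithium enolate 15 (not isolated)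
Conditions: 7, n-BuLi (0.98 equiv), THF, −78 to −20 °C; 5 (1.05 equiv), THF, −78 °C; transfer by cannula into 13 (1.3 equiv), DMPU, THF, −78 to −40 °C; AcOH quench at −40 °C
Reagents that add atoms: none
Why: n-BuLi deprotonates C2 of dithiane 7 to the soft, aryl- and sulfur-stabilised carbanion 14, which adds 1,4 to butenolide 5 to give lithium enolate 15, and this is run into an excess of bromide 13, where C3 displaces bromide in SN2 fashion. The closest known reaction type is the tandem Michael addition and enolate alkylation of lithiated 2-aryl-1,3-dithianes on 5-alkoxyfuran-2(5H)-ones with benzylic bromides; two C–C bonds form (C4–C(dithiane) and C3–CH2) and no ring closes. C4 is set by the (5R)-menthyloxy group on C5, which blocks one face of the flat butenolide so that the carbanion enters anti to it. C3 is set by the new bulky dithianyl group on C4, which sends the electrophile to the opposite face of the enolate and should give the 3,4-trans, 4,5-trans (3R,4R,5R) isomer. The step needs 1,4- over 1,2-addition, which the delocalised carbanion and the reversibility of carbonyl attack provide, and it needs attack at CH2Br instead of addition to C2' or C6' of the pyrone or removal of the acidic pyronyl CH2 hydrogens. These are secured by the primary, doubly activated allylic bromide set against a hindered secondary enolate carbon, by the tert-butyl ester that shields C6', by the slight deficit of n-BuLi and slight excess of 5 that leave no free 14 to meet the pyrone, and by inverse addition at low temperature with a cold acid quench.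

**Step 8**
Reactants: 16 the three-component adduct
Product: 17 4-{[(3R,4R)-4-[2-(3,4-dimethoxyphenyl)-1,3-dithian-2-yl]-5-hydroxy-2-oxotetrahydrofuran-3-yl]methyl}-2-oxo-2H-pyran-6-carboxylic acid (C5 anomers in equilibrium with the open aldehyde acid)
Conditions: TFA/H2O (4:1), 40 °C; menthol removed by trituration with pentane
Reagents that add atoms: water, O
Why: In this acid-catalysed acylal hydrolysis C5 ionises with loss of the carboxyl oxygen, water captures the oxocarbenium ion and menthol leaves, the tert-butyl ester fragments at the same time by the AAL1 path, and dithiane, pyrone, C3 and C4 are stable to aqueous acid while the C5 anomeric mixture is erased in step 9.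

**Step 9**
Reactants: 17 the lactol diacid
Product: 19 4-{[(3R,4R)-4-[2-(3,4-dimethoxyphenyl)-1,3-dithian-2-yl]-2-oxotetrahydrofuran-3-yl]methyl}-2-oxo-2H-pyran-6-carboxylic acid, via hydroxy diacid 18 (not isolated)
Conditions: NaBH(OAc)3, THF/AcOH, 0 °C to rt; then 1 M HCl
Reagents that add atoms: none
Why: Acyloxyborohydride reduction is selective for aldehydes, so the reagent takes the open aldehyde form of pseudo-acid 17 without touching pyrone, lactone or acid groups and without exposing the pyrone or the epimerisable C4 to base, and γ-hydroxy acid 18 lactonises spontaneously in the acidic medium.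

**Step 10**
Reactants: 19 the dithianyl lactone acid
Product: 20 4-{[(3R,4R)-4-(3,4-dimethoxybenzoyl)-2-oxotetrahydrofuran-3-yl]methyl}-2-oxo-2H-pyran-6-carboxylic acid
Conditions: PhI(OCOCF3)2, MeCN/H2O (9:1), 0 °C
Reagents that add atoms: water, O
Why: In this oxidative dethioacetalisation with a hypervalent iodine reagent sulfur is the most easily oxidised site, the aryl-stabilised thionium ion is captured by water, and the mildly acidic medium spares the pyrone and keeps the now enolisable C4 in its favoured trans arrangement.

**Step 11**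
Reactants: 20 the keto lactone acid
Product: 22 4-{[(3R,4R)-4-(3,4-dimethoxybenzyl)-2-oxotetrahydrofuran-3-yl]methyl}-2-oxo-2H-pyran-6-carboxylic acid (CNP0526356.1), via benzylic alcohol 21 (not isolated)
Conditions: Et3SiH (excess), TFA/CH2Cl2 (1:1), 0 °C to rt
Reagents that add atoms: none
Why: In this ionic hydrogenation of an aryl ketone hydride transfer to the protonated carbonyl gives benzylic alcohol 21, which ionises to a cation stabilised by the para-methoxy group and takes a second hydride, while the electron-poor pyrone neither accepts hydride nor traps the cation and C3 and C4 are not touched.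

**Compound list**
1 | furfural | O=Cc1ccco1 | starting material
2 | furfural endoperoxide, 2,3,7-trioxabicyclo[2.2.1]hept-5-ene-1-carbaldehyde (racemic) | O=CC12C=CC(OO1)O2 | intermediate
3 | 5-hydroxyfuran-2(5H)-one (racemic) | O=C1C=CC(O)O1 | intermediate
4 | (-)-menthol, (1R,2S,5R) | C[C@@H]1CC[C@H]([C@@H](C1)O)C(C)C | starting material
5 | (5R)-5-(l-menthyloxy)furan-2(5H)-one | O=C1C=C[C@H](O[C@@H]2C[C@H](C)CC[C@H]2C(C)C)O1 | intermediate
6 | veratraldehyde | COc1ccc(C=O)cc1OC | starting material
7 | 2-(3,4-dimethoxyphenyl)-1,3-dithiane | COc1ccc(C2SCCCS2)cc1OC | intermediate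
8 | ethyl 3-methylbut-2-enoate | CCOC(=O)C=C(C)C | starting material
9 | diethyl oxalate | CCOC(=O)C(=O)OCC | starting material
10 | potassium enolate of diethyl 2-hydroxy-4-methylhexa-2,4-dienedioate (alkene isomers, equilibrated by the acid) | CCOC(=O)C=C(C)C=C([O-])C(=O)OCC.[K+] | intermediate
11 | 4-methyl-2-oxo-2H-pyran-6-carboxylic acid | Cc1cc(C(=O)O)oc(=O)c1 | intermediate
12 | tert-butyl 4-methyl-2-oxo-2H-pyran-6-carboxylate | Cc1cc(C(=O)OC(C)(C)C)oc(=O)c1 | intermediate
13 | tert-butyl 4-(bromomethyl)-2-oxo-2H-pyran-6-carboxylate | CC(C)(C)OC(=O)c1cc(CBr)cc(=O)o1 | intermediate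
14 | 2-lithio-2-(3,4-dimethoxyphenyl)-1,3-dithiane | COc1ccc(C2([Li])SCCCS2)cc1OC | intermediate
15 | lithium enolate of (4R,5R)-4-[2-(3,4-dimethoxyphenyl)-1,3-dithian-2-yl]-5-(l-menthyloxy)dihydrofuran-2(3H)-one | COc1ccc(C2(SCCCS2)[C@H]3[C@H](O[C@@H]4C[C@H](C)CC[C@H]4C(C)C)OC(O[Li])=C3)cc1OC | intermediate
16 | tert-butyl 4-{[(3R,4R,5R)-4-[2-(3,4-dimethoxyphenyl)-1,3-dithian-2-yl]-5-(l-menthyloxy)-2-oxotetrahydrofuran-3-yl]methyl}-2-oxo-2H-pyran-6-carboxylate | COc1ccc(C2(SCCCS2)[C@H]3[C@H](O[C@@H]4C[C@H](C)CC[C@H]4C(C)C)OC(=O)[C@@H]3Cc5cc(C(=O)OC(C)(C)C)oc(=O)c5)cc1OC | intermediate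
17 | 4-{[(3R,4R)-4-[2-(3,4-dimethoxyphenyl)-1,3-dithian-2-yl]-5-hydroxy-2-oxotetrahydrofuran-3-yl]methyl}-2-oxo-2H-pyran-6-carboxylic acid (C5 anomers) | COc1ccc(C2(SCCCS2)[C@H]3C(O)OC(=O)[C@@H]3Cc4cc(C(=O)O)oc(=O)c4)cc1OC | intermediate
18 | open γ-hydroxy diacid, C3 (R) and C4 (R) in lactone numbering | COc1ccc(C2(SCCCS2)[C@@H](CO)[C@@H](Cc3cc(C(=O)O)oc(=O)c3)C(=O)O)cc1OC | intermediate
19 | 4-{[(3R,4R)-4-[2-(3,4-dimethoxyphenyl)-1,3-dithian-2-yl]-2-oxotetrahydrofuran-3-yl]methyl}-2-oxo-2H-pyran-6-carboxylic acid | COc1ccc(C2(SCCCS2)[C@H]3COC(=O)[C@@H]3Cc4cc(C(=O)O)oc(=O)c4)cc1OC | intermediate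
20 | 4-{[(3R,4R)-4-(3,4-dimethoxybenzoyl)-2-oxotetrahydrofuran-3-yl]methyl}-2-oxo-2H-pyran-6-carboxylic acid | COc1ccc(C(=O)[C@H]2COC(=O)[C@@H]2Cc3cc(C(=O)O)oc(=O)c3)cc1OC | intermediate
21 | 4-{[(3R,4R)-4-[(3,4-dimethoxyphenyl)(hydroxy)methyl]-2-oxotetrahydrofuran-3-yl]methyl}-2-oxo-2H-pyran-6-carboxylic acid (carbinol epimers) | COc1ccc(C(O)[C@H]2COC(=O)[C@@H]2Cc3cc(C(=O)O)oc(=O)c3)cc1OC | intermediate
22 | 4-{[(3R,4R)-4-(3,4-dimethoxybenzyl)-2-oxotetrahydrofuran-3-yl]methyl}-2-oxo-2H-pyran-6-carboxylic acid (CNP0526356.1) | COc1ccc(C[C@H]2COC(=O)[C@@H]2Cc2cc(C(=O)O)oc(=O)c2)cc1OC | target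

**Total step count:** 11.
**Longest linear sequence:** 8 (steps 4, 5, 6, 7, 8, 9, 10, 11).

**Steps most likely to fail**

1. **Step 7.**
   - Risk: the strongly basic lithium enolate may take a proton from the CH2Br group, or from the pyronyl CH2 of product already formed. It may also add to C6' or C2' of the pyrone faster than it displaces bromide. In either case the conjugate adduct returns merely protonated at C3.
   - Fallback: the coupling is split in two and the basicity of the C3 nucleophile is lowered with an activating group.
   - The fallback sets out from enolate 15, generated from 5 and 7 as in step 7. Boc2O is added at −78 °C in place of 13 and the mixture is quenched with AcOH. This should give the 3,4-trans α-(tert-butoxycarbonyl) lactone F1.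
   - The malonate-type enolate of this lactone, formed with K2CO3 in DMF at 0 °C, is far less basic and softer. It should be alkylated by 13 on the face away from the dithianyl group to give the quaternary lactone F2.
   - TFA/H2O as in step 8 should strip menthol and both tert-butyl groups to give the lactol triacid F3.
   - On warming in dioxane this triacid loses CO2 from its malonic half-acid, and C3 is expected to settle in the more stable 3,4-trans arrangement. The route is rejoined at 17.

2. **Step 11.**
   - Risk: the benzylic cation may lose the C4 proton before it is reduced, which would erode the C4 configuration through a styrene. Reduction may also stall at the benzylic trifluoroacetate stage.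
   - Fallback: both C–S bonds are cut by a radical chain before any deprotection, so that neither a ketone nor a cation is formed.
   - The fallback sets out from 16. Concentrated Bu3SnH in excess with AIBN in toluene at 90–110 °C should give the 4-(3,4-dimethoxybenzyl) acetal lactone F4. The high stannane concentration is meant to outrun cyclisation of the benzylic radical onto the pyrone.
   - TFA/H2O as in step 8 should then give the lactol diacid F5.
   - NaBH(OAc)3 in THF/AcOH should give the hydroxy diacid F6, which lactonises on work-up with 1 M HCl. The route is rejoined at 22.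

3. **Step 6.**
   - Risk: a second bromination of the CH2Br group may occur. Hydrogen abstraction from a methyl group on an electron-poor ring may also be slow enough to let ring bromination compete.
   - Fallback: the methyl group is oxidised instead of halogenated.
   - The fallback sets out from 12. Riley oxidation with SeO2 in refluxing dioxane should give tert-butyl 4-formyl-2-oxo-2H-pyran-6-carboxylate F7.
   - NaBH(OAc)3 in THF/AcOH should reduce only the aldehyde, giving tert-butyl 4-(hydroxymethyl)-2-oxo-2H-pyran-6-carboxylate F8.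
   - Appel bromination (CBr4, PPh3, CH2Cl2, 0 °C) then rejoins the route at 13.

**Further compounds**
F1 | step 7 | tert-butyl (4R,5R)-4-[2-(3,4-dimethoxyphenyl)-1,3-dithian-2-yl]-5-(l-menthyloxy)-2-oxotetrahydrofuran-3-carboxylate, 3,4-trans (C3 labile) | COc1ccc(C2(SCCCS2)[C@H]3[C@H](O[C@@H]4C[C@H](C)CC[C@H]4C(C)C)OC(=O)[C@@H]3C(=O)OC(C)(C)C)cc1OC
F2 | step 7 | quaternary lactone: F1 bearing at C3 the [6-(tert-butoxycarbonyl)-2-oxo-2H-pyran-4-yl]methyl group trans to the dithianyl group | COc1ccc(C2(SCCCS2)[C@H]3[C@H](O[C@@H]4C[C@H](C)CC[C@H]4C(C)C)OC(=O)[C@@]3(Cc5cc(C(=O)OC(C)(C)C)oc(=O)c5)C(=O)OC(C)(C)C)cc1OC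
F3 | step 7 | lactol triacid: 3-carboxy derivative of 17 | COc1ccc(C2(SCCCS2)[C@H]3C(O)OC(=O)[C@@]3(Cc4cc(C(=O)O)oc(=O)c4)C(=O)O)cc1OC
F4 | step 11 | tert-butyl 4-{[(3R,4R,5R)-4-(3,4-dimethoxybenzyl)-5-(l-menthyloxy)-2-oxotetrahydrofuran-3-yl]methyl}-2-oxo-2H-pyran-6-carboxylate | COc1ccc(C[C@H]2[C@H](O[C@@H]3C[C@H](C)CC[C@H]3C(C)C)OC(=O)[C@@H]2Cc4cc(C(=O)OC(C)(C)C)oc(=O)c4)cc1OC
F5 | step 11 | 4-{[(3R,4R)-4-(3,4-dimethoxybenzyl)-5-hydroxy-2-oxotetrahydrofuran-3-yl]methyl}-2-oxo-2H-pyran-6-carboxylic acid (C5 anomers) | COc1ccc(C[C@H]2C(O)OC(=O)[C@@H]2Cc3cc(C(=O)O)oc(=O)c3)cc1OC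
F6 | step 11 | open γ-hydroxy diacid of the target, C3 (R) and C4 (R) in lactone numbering | COc1ccc(C[C@@H](CO)[C@@H](Cc2cc(C(=O)O)oc(=O)c2)C(=O)O)cc1OC
F7 | step 6 | tert-butyl 4-formyl-2-oxo-2H-pyran-6-carboxylate | CC(C)(C)OC(=O)c1cc(C=O)cc(=O)o1
F8 | step 6 | tert-butyl 4-(hydroxymethyl)-2-oxo-2H-pyran-6-carboxylate | CC(C)(C)OC(=O)c1cc(CO)cc(=O)o1
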